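22.7% of the incoming ligand charged reads as gone into exchange in Thursday's run at 4.00 h. I call this the ligand share: the fraction of starting complex lost plus the fraction of complex with two exchanged, over the equivalents of incoming ligand charged. Each lost starting complex took one ligand, and each complex with two exchanged took a second.

| flask | starting complex | incoming ligand | leaving ligand | remark | time |
|---|---|---|---|---|---|
| Thursday's | 20 mM | 2 equiv | 1 equiv | run made earlier |  |
| Wednesday's | 20 mM | 2 equiv | 0.50 equiv | run made earlier |  |
| Saturday's | 20 mM | 2 equiv | 2 equiv | run made earlier |  |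
| Tuesday's | 20 mM | 3 equiv | 1 equiv | run made earlier |  |
| violet | 20 mM | 2.00 equiv (fed, over 80 min) | 1.00 equiv | all else is in the flask from the start; the feed brings no volume worth counting | 6.0 h |
| green | 20 mM (fed, over 80 min) | 2.00 equiv | 1.00 equiv | all else is in the flask from the start; the feed brings no volume worth counting | 6.0 h |
| blue | 20 mM | 2.00 equiv | 1.00 equiv | everything together at the start | 6.0 h |

| run | time / h | complex with two exchanged / % | starting complex / % |
|---|---|---|---|
| Thursday's | 0.250 | 1.8 | 92.5 |
| Thursday's | 0.667 | 6.7 | 85.5 |
| Thursday's | 1.33 | 10.6 | 79.0 |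
| Thursday's | 2.00 | 12.9 | 74.3 |
| Thursday's | 3.00 | 13.8 | 71.1 |
| Thursday's | 4.00 | 14.2 | 68.8 |
| Wednesday's | 0.667 | 6.1 | 84.9 |
| Wednesday's | 1.33 | 11.2 | 78.2 |
| Wednesday's | 2.00 | 13.2 | 74.6 |
| Wednesday's | 2.50 | 13.6 | 72.7 |
| Wednesday's | 3.00 | 14.5 | 71.2 |
| Wednesday's | 4.00 | 14.3 | 68.9 |
| Saturday's | 0.667 | 6.3 | 85.9 |
| Saturday's | 1.33 | 11.4 | 78.2 |
| Saturday's | 2.00 | 13.0 | 74.4 |
| Saturday's | 2.50 | 14.7 | 72.8 |
| Saturday's | 3.00 | 14.7 | 70.8 |
| Saturday's | 4.00 | 14.0 | 68.8 |
| Tuesday's | 0.667 | 10.1 | 80.3 |
| Tuesday's | 1.33 | 15.3 | 73.1 |
| Tuesday's | 2.00 | 17.6 | 69.7 |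
| Tuesday's | 3.00 | 18.8 | 65.4 |
| Tuesday's | 4.00 | 18.1 | 63.1 |

(scatter of a reading: 0.3 percentage points)

- for leaving ligand the crystals are counted in
- as a solid, counted per litre of solution: crystals
- candidate steps: starting complex + incoming ligand <-> leaving ligand + complex with one exchanged; complex with one exchanged + incoming ligand <-> leaving ligand + complex with two exchanged; crystals <-> leaving ligand; complex with one exchanged -> decomposed reagent; 2 incoming ligand -> homo dimer

- the flask with the highest amount of complex with two exchanged, in percent of the starting complex charged ("all alike" if they lie within 1.5 percentage points) (violet / green / blue / all alike)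
- final complex with two exchanged, as a percentage of the starting complex charged, in violet
- final complex with two exchanged, as a percentage of the starting complex charged, in green
- final complex with two exchanged, as a percentage of the starting complex charged, in blue

Here is the oddity. Thursday's run charges 2 equiv, enough for two exchanges on every complex, yet the reading of starting complex stands at 68.8% and falls by 2.3 percentage points in the last hour. The leaving ligand charge does not show in this reading: in Wednesday's run with 0.50 equiv and Saturday's with 2 equiv, the readings at 4.00 h are 68.9% and 68.8%.

So I look at incoming ligand. With the amount of complex held, exchange is pseudo-first-order in it, while the homo dimer step takes it at the second power, so I expect a higher concentration to lower the share. Tuesday's run, with 3 equiv, reads 18.3% at 4.00 h, lower than Thursday's. I therefore commit to an order of shares: blue, which repeats Thursday's recipe, near 22.7%, violet above it with its ligand metered in, green below it with its ligand waiting for complex.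

The forecast says 15% in violet, 12% in green and 13.2% in blue, with violet highest, since “feeding keeps incoming ligand low at first, wasting less to dimer”.

The flasks give 15.2% in violet, 8.64% in green and 12.5% in blue, so violet leads.

    starting complex + incoming ligand ⇌ leaving ligand + complex with one exchanged (K = 0.350, k = 0.150 M⁻¹ min⁻¹)
    complex with one exchanged + incoming ligand ⇌ leaving ligand + complex with two exchanged (K = 1.20, k = 1.30 M⁻¹ min⁻¹)
    crystals ⇌ leaving ligand, rate k3*(cs3 - [leaving ligand]) while solid is left; crystals form when [leaving ligand] > cs3 (solubility = 4.30 mM, k = 0.470 min⁻¹)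
    complex with one exchanged → decomposed reagent (k = 0.00370 min⁻¹)
    2 incoming ligand → homo dimer (k = 0.270 M⁻¹ min⁻¹)

At 6.00 h the ligand share is 25.8% in violet, 23.1% in blue and 17.0% in green, against 22.7% read in Thursday's run at 4.00 h; violet stands higher than blue and blue higher than green. The neighbour, violet with 8.00 equiv of incoming ligand, reaches 33.2% of complex with two exchanged and leaves 38.9% of starting complex. Its share is 11.8%, lower than violet's, and its homo dimer stands at 67.6 mM against 12.8 mM in violet.

The readings come from a simulation with constants of no real substance.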